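## Structural features

The target 16 is a 2,3,4-trisubstituted tetrahydrofuran (ring atoms O1, C2, C3, C4, C5) of the lariciresinol type. C2 carries a 3,4,5-trimethoxyphenyl ring, C3 a hydroxymethyl group, C4 a 3-hydroxy-4,5-dimethoxybenzyl group, and C5 is an unsubstituted OCH2. The three stereocentres C2, C3 and C4 are contiguous. The descriptor (2R,3S,4S) places the aryl group trans to the hydroxymethyl group across C2–C3 and the hydroxymethyl group cis to the benzyl group across C3–C4. The benzylic ether O1–C2 is the fragile bond: acid can ionise it (epimerisation at C2, Friedel–Crafts closure to an aryltetralin) and hydrogenolysis can cleave it. The free phenol on an electron-rich ring does not tolerate oxidants. The real difficulty is to set the C3/C4 pair in absolute terms and to tell apart two arenes that differ in a single oxygen substituent (OMe against OH). The key step exploits that C2 is the only ring carbon that is both benzylic and bonded to O1. Without the O1–C2 bond, C2 is a plain benzylic CH2 of the more electron-rich arene, four atoms away from the oxygen on the C4 branch, in an acyclic 2,3-dibenzylbutane-1,4-diol whose two stereocentres map onto C3 and C4.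

## Logic of the disconnections

16 ⇒ 15. The phenolic O–H is replaced by an O–S bond to a 4-methylbenzenesulfonyl group. A free phenol would be oxidised by the quinone of the key step, and an alkyl ether would leave both arenes equally electron-rich. The sulfonate is the mask that withdraws electrons, survives enolate and hydride chemistry, and leaves under base. The gain is that the two arenes become electronically distinct. The demand on the forward step is S–O cleavage that neither opens O1–C2 nor produces an alkylating sulfonate ester able to cap the phenoxide, hence aqueous hydroxide in a non-nucleophilic co-solvent.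

15 ⇒ 14. The O1–C2 bond is cut. C2 is the one position where a C–O bond can be made from a C–H bond, because the cation there is stabilised by the trimethoxyphenyl ring. The cut removes the ring and one stereocentre and leaves an acyclic diol with only two stereocentres. The forward step must abstract hydride only from the benzylic CH2 of the trimethoxyphenyl ring, stop after one oxidation, close through oxygen and not through the second arene, and place the aryl group anti to the C3 substituent.

14 ⇒ 13. The two hydroxyl groups are tied back into a γ-lactone: the future C5 is raised to the carboxyl level and joined to the oxygen of the hydroxymethyl group on the future C3. The five-membered lactone is the template on which the relative configuration of the two stereocentres can be set. The forward reduction must open the lactone to the diol without S–O cleavage of the aryl sulfonate and without epimerisation.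

13 ⇒ 7 + 11. The bond between the lactone α-carbon (future C4) and the benzylic carbon of the sulfonate-bearing arene is cut. This is the convergent cut: it separates the two aryl fragments and leaves 7 with a single stereocentre. The forward alkylation must take place once only, anti to the benzyl group on the β-carbon, and the enolate must not attack the sulfonyl sulfur.

11 ⇒ 10 ⇒ 9 ⇒ 8. The C–Br bond, then the benzylic C–H bonds of the alcohol, then the O–S bond are removed in turn. 8 already has the full substitution pattern of the western arene. The sulfonate is put on first so that it is present in every later intermediate. Reduction and bromination must leave it untouched.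

7 ⇒ 5, through 6. The lactone CH2–O carbon is taken back to a methyl ester and the lactone carbonyl to a free carboxylic acid. The two carboxyl carbons are thereby distinguished by the form in which they leave the condensation. The forward step must reduce the ester while the acid, as its carboxylate, stays at the carboxyl level.

5 ⇒ 4. Two hydrogen atoms are removed to give a C=C bond between the future C2 and C3. The stereocentre (future C3) then comes from a catalytic asymmetric hydrogenation steered by the neighbouring carboxylate. The demand is high face selectivity on a trisubstituted alkene.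

4 ⇒ 1 + 2, through 3. The C=C bond is cut (Stobbe condensation). This reaches commercial materials and gives the half-ester directly. The demand is a single condensation with E geometry.

## Other disconnections considered

Alternative 1: The cut removes C2–C3 and O1–C5 together, so the ring is assembled from 1 and a trimethylenemethane unit. In the forward sense the cyano-substituted donor A2 would be ionised by Pd(dba)2 (zerovalent palladium) carrying a chiral phosphoramidite. The nitrile-stabilised carbon of the zwitterionic complex would add to the aldehyde carbon of 1, and the alkoxide would close onto the allyl terminus to give the trans 4-methylene nitrile A1. From A1 the nitrile would be reduced in two stages to the hydroxymethyl group, the exocyclic alkene hydroborated and cross-coupled (B-alkyl Suzuki–Miyaura) with the aryl bromide A3, and the benzyl ether removed.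
- In its favour: the ring, two bonds and two stereocentres arise in one catalytic asymmetric step. 1 enters unchanged and the arenes are introduced independently, so no electronic differentiation is needed. On convergence and on catalyst control in the ring-forming step this alternative is the better plan.
- Against it here: electron-rich 1 is a weak acceptor for the cyano-stabilised complex. The C3–H of A1 is α to the nitrile and allylic, so epimerisation and alkene migration into conjugation are to be feared. C4 would be set by hydroboration, where the C3 group on one face and the C2 aryl on the other oppose each other, although attack anti to the nearer C3 group would give the required cis relationship.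
- Comparison: this plan builds the ring by C–C bond formation, whereas the chosen plan closes a C–O bond on a finished carbon chain. The chosen plan fixes C3 and C4 by two separately well-precedented operations before the ring exists, which is the safer stereochemical course. The step count is about equal (roughly ten operations with the preparation of A2 and A3).

Alternative 2: The cut removes C2–C3 and C4–C5, leaving an aryl carbonyl ylide (C2–O1–C5) and the alkene of a γ-aryl butenolide. In the forward sense CsF would release the ylide from the α-silyl chloromethyl ether A6. The ylide would add across the alkene of the enantiopure butenolide A5 on the face away from the γ-aryl group, with the aryl-bearing ylide carbon bonding to the α-carbon, to give the cis-fused bicyclic lactone A4. Hydrogenolysis of the lactone benzylic C–O bond together with the benzyl ether, then reduction of the resulting acid, would lead to 16.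
- In its favour: the cis ring fusion translates directly into the C3/C4 cis relationship and the exo aryl group into C2/C3 trans. All three stereocentres arise in one step from one controlling centre that is afterwards erased. On stereocentres set per step this alternative is better, and on convergence it is equal.
- Against it here: the regiochemistry of an unsymmetrical, non-stabilised ylide is not strongly biased. The γ-hydrogen of A5 is benzylic and vinylogously acidic, so fluoride acting as a base may racemise A5 through its furanolate. The ylide can collapse or dimerise, and A5 needs its own asymmetric synthesis. The end game must cleave one benzylic C–O bond while sparing O1–C2.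
- Comparison: this is a concerted cycloaddition with several selectivity questions in one step, against a stepwise cation capture with one stereocentre at stake. The sequence is expected to be slightly longer than the chosen plan (about eleven operations).

Alternative 3: The cut is the C3–C4 bond, which leads back to the acyclic epoxy cinnamyl ether A8 in which O1, C2 and C5 are already joined. In the forward sense Cp2TiCl (trivalent titanium, made from Cp2TiCl2 and Zn) would open the terminal epoxide homolytically to the C3 radical, with the titanium alkoxide on the future hydroxymethyl carbon. The radical would add 5-exo-trig to the cinnamyl alkene to form C3–C4. A second equivalent of Cp2TiCl would reduce the benzylic radical, and protonation would give the benzyl ether A7. Hydrogenolysis would then give 16.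
- In its favour: C2 is fixed before cyclisation by reagent control (Sharpless kinetic resolution with Ti(OiPr)4 and a dialkyl tartrate). The oxirane stereocentre is irrelevant because it becomes the radical. The primary alcohol emerges with no redox adjustment, and the arenes need no electronic differentiation. On step count (about eight to nine operations from 1 and 8) and on redox economy this alternative is the better one.
- Against it here: the radical step must set C3 and C4 at once. The C2 aryl group should hold C2/C3 trans, but the C3/C4 relationship rests on a small preference between competing transition-state conformations, and C4 epimers of this kind are hard to separate. The kinetic resolution discards half of the allylic alcohol and two equivalents of the titanium reagent are consumed.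
- Comparison: the chosen plan sets C3 and C4 with higher confidence and leaves only C2 to the key step, where the thermodynamic preference helps. The two plans are equal in the risk of the final unmasking next to a benzylic ether.

Key step: step 9

Assumptions: (a) The sense of induction in step 2 is taken by analogy with itaconate and enamide hydrogenations, for which the (R,R)-Et-DuPhos complex of monovalent rhodium should give the S acid; if the R acid forms, the (S,S) ligand is used. (b) 1, 2 and 8 are purchased.

## Route

Step 1
Reactants: 1 3,4,5-trimethoxybenzaldehyde; 2 dimethyl succinate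
Product: 4 (E)-3-(methoxycarbonyl)-4-(3,4,5-trimethoxyphenyl)but-3-enoic acid, via paraconate lactone 3 (not isolated)
Conditions: NaOMe (2 equiv), MeOH, reflux; then aq. HCl
Reagents that add atoms: none
Why: Stobbe condensation: the succinate enolate adds to 1, the aldolate lactonises to 3, and base-induced E1cB opening gives the conjugated half-ester as its carboxylate; this irreversible last stage stops the reaction after one condensation and gives the E isomer with the aryl group trans to the ester.

Step 2
Reactants: 4 (E)-3-(methoxycarbonyl)-4-(3,4,5-trimethoxyphenyl)but-3-enoic acid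
Product: 5 (S)-3-(methoxycarbonyl)-4-(3,4,5-trimethoxyphenyl)butanoic acid
Conditions: H2 (6 bar), [Rh(cod)((R,R)-Et-DuPhos)]BF4 (0.5 mol %), NaOMe (0.1 equiv), MeOH, 25 °C
Reagents that add atoms: none
Why: Asymmetric hydrogenation of a Stobbe-type itaconate half-ester with a cationic bisphospholane complex of monovalent rhodium: carboxylate and alkene chelate the metal, so H2 is delivered to one face and the stereocentre (future C3) is set as S under catalyst control; arene and ester are not reduced.

Step 3
Reactants: 5 (S)-3-(methoxycarbonyl)-4-(3,4,5-trimethoxyphenyl)butanoic acid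
Product: 7 (S)-4-(3,4,5-trimethoxybenzyl)dihydrofuran-2(3H)-one, via hydroxy acid 6 (not isolated)
Conditions: KOH (1.0 equiv), EtOH; CaCl2, NaBH4, −10 °C to rt; then 2 M HCl, rt
Reagents that add atoms: none
Why: Ca(BH4)2, formed in the flask from CaCl2 and NaBH4, reduces the methyl ester while the potassium carboxylate is inert to borohydride (chemoselective ester reduction); acidification lactonises 6 to the β-benzyl γ-lactone, and the stereocentre is not touched.

Step 4
Reactants: 8 3-hydroxy-4,5-dimethoxybenzaldehyde
Product: 9 5-formyl-2,3-dimethoxyphenyl 4-methylbenzenesulfonate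
Conditions: TsCl (1.1 equiv), Et3N, DMAP (cat.), CH2Cl2, 0 °C to rt
Reagents that add atoms: 4-methylbenzenesulfonyl chloride (TsCl), Cc1ccc(cc1)S(=O)(=O)Cl
Why: O-Sulfonylation of the phenol under amine base with nucleophilic catalysis; the tosylate is installed first because it must be present in every later intermediate and act as the deactivating group in step 9.

Step 5
Reactants: 9 5-formyl-2,3-dimethoxyphenyl 4-methylbenzenesulfonate
Product: 10 5-(hydroxymethyl)-2,3-dimethoxyphenyl 4-methylbenzenesulfonate
Conditions: NaBH4 (0.5 equiv), MeOH/THF, 0 °C
Reagents that add atoms: none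
Why: Borohydride reduction of the aromatic aldehyde; an aryl sulfonate is inert to NaBH4 at 0 °C.

Step 6
Reactants: 10 5-(hydroxymethyl)-2,3-dimethoxyphenyl 4-methylbenzenesulfonate
Product: 11 5-(bromomethyl)-2,3-dimethoxyphenyl 4-methylbenzenesulfonate
Conditions: PBr3 (0.4 equiv), CH2Cl2, 0 °C
Reagents that add atoms: phosphorus tribromide (PBr3), BrP(Br)Br
Why: Conversion of the benzylic alcohol into the bromide through its phosphite ester and displacement by bromide; the non-basic conditions leave the sulfonate untouched.

Step 7
Reactants: 7 (S)-4-(3,4,5-trimethoxybenzyl)dihydrofuran-2(3H)-one; 11 5-(bromomethyl)-2,3-dimethoxyphenyl 4-methylbenzenesulfonate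
Product: 13 (3S,4S)-3-(4,5-dimethoxy-3-tosyloxybenzyl)-4-(3,4,5-trimethoxybenzyl)dihydrofuran-2(3H)-one, via lithium enolate 12 (not isolated)
Conditions: LiN(SiMe3)2 (1.05 equiv), THF, −78 °C; then 11 (1.0 equiv), DMPU, −78 to −40 °C
Reagents that add atoms: none
Why: Enolate alkylation of a β-substituted γ-butyrolactone: the benzylic bromide approaches the planar enolate 12 on the face opposite to the C4 benzyl group, which sets the new C3 stereocentre trans (3S,4S); the hindered amide base at −78 °C favours mono-alkylation and leaves the aryl sulfonate alone.

Step 8
Reactants: 13 (3S,4S)-3-(4,5-dimethoxy-3-tosyloxybenzyl)-4-(3,4,5-trimethoxybenzyl)dihydrofuran-2(3H)-one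
Product: 14 (2S,3S)-2-(4,5-dimethoxy-3-tosyloxybenzyl)-3-(3,4,5-trimethoxybenzyl)butane-1,4-diol
Conditions: LiBH4 (2.5 equiv), THF, 0 °C to rt; then aq. NH4Cl
Reagents that add atoms: none
Why: LiBH4 reduces the lactone through the lactol to the 1,4-diol without epimerising either stereocentre; the aryl sulfonate and the aryl ethers are inert to borohydride.

Step 9
Reactants: 14 (2S,3S)-2-(4,5-dimethoxy-3-tosyloxybenzyl)-3-(3,4,5-trimethoxybenzyl)butane-1,4-diol
Product: 15 (2R,3S,4S)-4-(4,5-dimethoxy-3-tosyloxybenzyl)-3-(hydroxymethyl)-2-(3,4,5-trimethoxyphenyl)tetrahydrofuran
Conditions: DDQ (1.05 equiv), 4 Å molecular sieves, CH2Cl2 (0.02 M), 0 °C to rt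
Reagents that add atoms: none
Why: DDQ forms a charge-transfer complex with the more electron-rich 3,4,5-trimethoxyphenyl ring of 14 and removes hydride from its benzylic CH2, giving a benzylic cation stabilised by the para methoxy group and paired with the hydroquinone anion. The closest known reaction type is the DDQ-mediated oxidative benzylic C–H cycloetherification of electron-rich alkylarenes, the non-phenolic counterpart of the quinone methide cyclisations of lignans. The hydroxyl on the carbon that bears the tosyloxybenzyl group reaches the cation through a five-membered transition state and closes the tetrahydrofuran in a 5-exo-trig mode, forming O1–C2; the other hydroxyl could only give an oxetane. The new stereocentre C2 is controlled by the adjacent C3 stereocentre: the aryl group takes the face anti to the C3 hydroxymethyl group, and since the benzylic ether can re-ionise in the presence of the weakly acidic hydroquinone, the trans isomer is also the thermodynamic outcome. Site selectivity rests on the tosyloxy group, which makes the second arene a poorer donor and destabilises a cation at its benzylic carbon through a meta sulfonyloxy substituent. The same deactivation should hold back a second cyclisation by the remaining hydroxyl and Friedel–Crafts closure by the second arene onto the cation. Oxidation at the C2–H of 15 is limited by using close to one equivalent of DDQ under anhydrous conditions and stopping just short of full conversion.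

Step 10
Reactants: 15 (2R,3S,4S)-4-(4,5-dimethoxy-3-tosyloxybenzyl)-3-(hydroxymethyl)-2-(3,4,5-trimethoxyphenyl)tetrahydrofuran
Product: 16 (2R,3S,4S)-4-(3-hydroxy-4,5-dimethoxybenzyl)-3-(hydroxymethyl)-2-(3,4,5-trimethoxyphenyl)tetrahydrofuran
Conditions: KOH (10 equiv), 1,4-dioxane/H2O (1:1), 80 °C, argon; then aq. NH4Cl
Reagents that add atoms: none
Why: Hydroxide attacks the sulfonyl sulfur and expels the phenoxide (S–O cleavage of an aryl sulfonate); water with an ether co-solvent is chosen so that no alkyl tosylate can form and re-alkylate the phenoxide, and the benzylic ether, the primary alcohol and the three stereocentres are stable to base.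

## Compound list

1 | 3,4,5-trimethoxybenzaldehyde | COc1cc(C=O)cc(OC)c1OC | starting material
2 | dimethyl succinate | COC(=O)CCC(=O)OC | starting material
3 | methyl 5-oxo-2-(3,4,5-trimethoxyphenyl)tetrahydrofuran-3-carboxylate (paraconate lactone, racemic diastereomer mixture, not isolated) | COC(=O)C1CC(=O)OC1c1cc(OC)c(OC)c(OC)c1 | intermediate
4 | (E)-3-(methoxycarbonyl)-4-(3,4,5-trimethoxyphenyl)but-3-enoic acid | COC(=O)/C(CC(=O)O)=C/c1cc(OC)c(OC)c(OC)c1 | intermediate
5 | (S)-3-(methoxycarbonyl)-4-(3,4,5-trimethoxyphenyl)butanoic acid | COC(=O)[C@@H](Cc1cc(OC)c(OC)c(OC)c1)CC(=O)O | intermediate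
6 | (S)-3-(hydroxymethyl)-4-(3,4,5-trimethoxyphenyl)butanoic acid (not isolated) | OC[C@@H](Cc1cc(OC)c(OC)c(OC)c1)CC(=O)O | intermediate
7 | (S)-4-(3,4,5-trimethoxybenzyl)dihydrofuran-2(3H)-one | O=C1C[C@H](Cc2cc(OC)c(OC)c(OC)c2)CO1 | intermediate
8 | 3-hydroxy-4,5-dimethoxybenzaldehyde | COc1cc(C=O)cc(O)c1OC | starting material
9 | 5-formyl-2,3-dimethoxyphenyl 4-methylbenzenesulfonate | COc1cc(C=O)cc(OS(=O)(=O)c2ccc(C)cc2)c1OC | intermediate
10 | 5-(hydroxymethyl)-2,3-dimethoxyphenyl 4-methylbenzenesulfonate | COc1cc(CO)cc(OS(=O)(=O)c2ccc(C)cc2)c1OC | intermediate
11 | 5-(bromomethyl)-2,3-dimethoxyphenyl 4-methylbenzenesulfonate | COc1cc(CBr)cc(OS(=O)(=O)c2ccc(C)cc2)c1OC | intermediate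
12 | lithium (S)-4-(3,4,5-trimethoxybenzyl)-4,5-dihydrofuran-2-olate (lithium enolate of 7, not isolated) | [Li+].[O-]C1=C[C@H](Cc2cc(OC)c(OC)c(OC)c2)CO1 | intermediate
13 | (3S,4S)-3-(4,5-dimethoxy-3-tosyloxybenzyl)-4-(3,4,5-trimethoxybenzyl)dihydrofuran-2(3H)-one | COc1cc(C[C@@H]2C(=O)OC[C@H]2Cc2cc(OC)c(OC)c(OC)c2)cc(OS(=O)(=O)c2ccc(C)cc2)c1OC | intermediate
14 | (2S,3S)-2-(4,5-dimethoxy-3-tosyloxybenzyl)-3-(3,4,5-trimethoxybenzyl)butane-1,4-diol | COc1cc(C[C@H](CO)[C@@H](CO)Cc2cc(OC)c(OC)c(OC)c2)cc(OS(=O)(=O)c2ccc(C)cc2)c1OC | intermediate
15 | (2R,3S,4S)-4-(4,5-dimethoxy-3-tosyloxybenzyl)-3-(hydroxymethyl)-2-(3,4,5-trimethoxyphenyl)tetrahydrofuran | COc1cc(C[C@@H]2CO[C@@H](c3cc(OC)c(OC)c(OC)c3)[C@@H]2CO)cc(OS(=O)(=O)c2ccc(C)cc2)c1OC | intermediate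
16 | (2R,3S,4S)-4-(3-hydroxy-4,5-dimethoxybenzyl)-3-(hydroxymethyl)-2-(3,4,5-trimethoxyphenyl)tetrahydrofuran | COc1cc(C[C@@H]2CO[C@@H](c3cc(OC)c(OC)c(OC)c3)[C@@H]2CO)cc(O)c1OC | target

## Step count and risk

Total step count: 10. Longest linear sequence: 7 steps (steps 1, 2, 3, 7, 8, 9, 10; the branch through steps 4, 5, 6 is equally long).

Step 9 (key step). The most likely failure is sluggish hydride abstraction. The para methoxy group of a 3,4,5-trimethoxyphenyl ring is twisted out of conjugation by its neighbours, so this ring is a weaker donor than a 4-methoxyphenyl or 3,4-dimethoxyphenyl ring. If warming (1,2-dichloroethane, 50 °C) is needed, a second hydride abstraction (at C2–H of the product or at the other benzylic CH2) and Friedel–Crafts capture of the cation by the second arene gain ground.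

The fallback brings in the benzylic oxygen by an aldol reaction instead of C–H oxidation. It sets out from 11 (and uses 1) and comes back to the route at 15.
- (S)-4-Benzyloxazolidin-2-one would be N-acylated with 4-tert-butoxy-4-oxobutanoic acid (pivaloyl chloride, Et3N, LiCl, THF) to give tert-butyl 4-[(4S)-4-benzyl-2-oxooxazolidin-3-yl]-4-oxobutanoate F1.
- Its sodium enolate (NaN(SiMe3)2, THF, −78 °C) would be alkylated by 11 anti to the auxiliary benzyl group to give tert-butyl (3S)-3-{[(4S)-4-benzyl-2-oxooxazolidin-3-yl]carbonyl}-4-(4,5-dimethoxy-3-tosyloxyphenyl)butanoate F2.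
- LiBH4 (THF, 0 °C) would cleave the auxiliary to give tert-butyl (3S)-3-(hydroxymethyl)-4-(4,5-dimethoxy-3-tosyloxyphenyl)butanoate F3.
- Catalytic TsOH in toluene would close (S)-4-(4,5-dimethoxy-3-tosyloxybenzyl)dihydrofuran-2(3H)-one F4.
- Aldol addition of the lithium enolate of F4 (LiN(SiMe3)2, THF, −78 °C) to 1 would give the trans lactone (3R,4S)-4-(4,5-dimethoxy-3-tosyloxybenzyl)-3-[hydroxy(3,4,5-trimethoxyphenyl)methyl]dihydrofuran-2(3H)-one F5; both carbinol epimers serve.
- LiBH4 would reduce F5 to (2S,3S)-2-(4,5-dimethoxy-3-tosyloxybenzyl)-3-[hydroxy(3,4,5-trimethoxyphenyl)methyl]butane-1,4-diol F6.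
- Catalytic camphorsulfonic acid in CH2Cl2 would ionise the benzylic alcohol of F6 and close the same O1–C2 bond, with the aryl group anti to the C3 substituent, to give 15.

Step 2. The most likely failure is insufficient face selectivity, or slow turnover, on an electron-rich trisubstituted alkene; the sense of induction is also assumed and not certain. The fallback is resolution in place of asymmetric catalysis. It sets out from 4 and comes back at 5.
- Hydrogenation of 4 over Pd/C (H2, MeOH) would give racemic 3-(methoxycarbonyl)-4-(3,4,5-trimethoxyphenyl)butanoic acid F7.
- Crystallisation with 1-phenylethylamine (whichever enantiomer gives the less soluble salt of the S acid) would give 1-phenylethylammonium (S)-3-(methoxycarbonyl)-4-(3,4,5-trimethoxyphenyl)butanoate F8.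
- Acidification with aq. HCl would release 5.

Step 7. The most likely failures are double alkylation through proton exchange between product and enolate, loss of trans selectivity if the mixture warms, and loss of enolate by attack at the sulfonyl group or decomposition of the benzylic bromide. The fallback is an aldol reaction and deoxygenation in place of alkylation. It sets out from 7 and 9 and comes back at 13.
- The lithium enolate 12 would be added to aldehyde 9 at −78 °C to give (3R,4S)-3-[(4,5-dimethoxy-3-tosyloxyphenyl)(hydroxy)methyl]-4-(3,4,5-trimethoxybenzyl)dihydrofuran-2(3H)-one F9 as a mixture of carbinol epimers.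
- Hydrogenolysis of the benzylic hydroxyl (H2, Pd/C, AcOH, trace HClO4) would give 13, with the aryl sulfonate and the lactone left intact.

Step 10. The most likely failure is slow hydrolysis of the sulfonate of an electron-rich phenol, which would call for long heating in strong base and expose the phenoxide to air oxidation. The fallback is reductive S–O cleavage by electron transfer in place of nucleophilic attack at sulfur. It sets out from 15 and comes back at 16: Mg turnings in MeOH at rt would cleave the sulfonate and release the sulfur as a sulfinate that cannot alkylate the phenoxide. No new compound is made.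

## Further compounds

F1 | step 9 | tert-butyl 4-[(4S)-4-benzyl-2-oxooxazolidin-3-yl]-4-oxobutanoate | CC(C)(C)OC(=O)CCC(=O)N1[C@@H](Cc2ccccc2)COC1=O
F2 | step 9 | tert-butyl (3S)-3-{[(4S)-4-benzyl-2-oxooxazolidin-3-yl]carbonyl}-4-(4,5-dimethoxy-3-tosyloxyphenyl)butanoate | CC(C)(C)OC(=O)C[C@H](Cc1cc(OC)c(OC)c(OS(=O)(=O)c2ccc(C)cc2)c1)C(=O)N1[C@@H](Cc2ccccc2)COC1=O
F3 | step 9 | tert-butyl (3S)-3-(hydroxymethyl)-4-(4,5-dimethoxy-3-tosyloxyphenyl)butanoate | CC(C)(C)OC(=O)C[C@H](Cc1cc(OC)c(OC)c(OS(=O)(=O)c2ccc(C)cc2)c1)CO
F4 | step 9 | (S)-4-(4,5-dimethoxy-3-tosyloxybenzyl)dihydrofuran-2(3H)-one | O=C1C[C@H](Cc2cc(OC)c(OC)c(OS(=O)(=O)c3ccc(C)cc3)c2)CO1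
F5 | step 9 | (3R,4S)-4-(4,5-dimethoxy-3-tosyloxybenzyl)-3-[hydroxy(3,4,5-trimethoxyphenyl)methyl]dihydrofuran-2(3H)-one (carbinol epimers) | COc1cc(C(O)[C@@H]2C(=O)OC[C@H]2Cc2cc(OC)c(OC)c(OS(=O)(=O)c3ccc(C)cc3)c2)cc(OC)c1OC
F6 | step 9 | (2S,3S)-2-(4,5-dimethoxy-3-tosyloxybenzyl)-3-[hydroxy(3,4,5-trimethoxyphenyl)methyl]butane-1,4-diol (carbinol epimers) | COc1cc(C(O)[C@H](CO)[C@@H](CO)Cc2cc(OC)c(OC)c(OS(=O)(=O)c3ccc(C)cc3)c2)cc(OC)c1OC
F7 | step 2 | racemic 3-(methoxycarbonyl)-4-(3,4,5-trimethoxyphenyl)butanoic acid | COC(=O)C(Cc1cc(OC)c(OC)c(OC)c1)CC(=O)O
F8 | step 2 | 1-phenylethylammonium (S)-3-(methoxycarbonyl)-4-(3,4,5-trimethoxyphenyl)butanoate (single amine enantiomer, drawn without its configuration) | COC(=O)[C@@H](Cc1cc(OC)c(OC)c(OC)c1)CC(=O)[O-].CC([NH3+])c1ccccc1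
F9 | step 7 | (3R,4S)-3-[(4,5-dimethoxy-3-tosyloxyphenyl)(hydroxy)methyl]-4-(3,4,5-trimethoxybenzyl)dihydrofuran-2(3H)-one (carbinol epimers) | COc1cc(C(O)[C@@H]2C(=O)OC[C@H]2Cc2cc(OC)c(OC)c(OC)c2)cc(OS(=O)(=O)c2ccc(C)cc2)c1OC
F0 | step 10 | none | none
A1 | alternative 1 | (2R,3S)-4-methylene-2-(3,4,5-trimethoxyphenyl)tetrahydrofuran-3-carbonitrile | C=C1CO[C@@H](c2cc(OC)c(OC)c(OC)c2)[C@@H]1C#N
A2 | alternative 1 | 1-cyano-2-[(trimethylsilyl)methyl]prop-2-en-1-yl acetate (racemic) | CC(=O)OC(C#N)C(=C)C[Si](C)(C)C
A3 | alternative 1 | 1-(benzyloxy)-5-bromo-2,3-dimethoxybenzene | COc1cc(Br)cc(OCc2ccccc2)c1OC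
A4 | alternative 2 | cis-fused 6-(3-benzyloxy-4,5-dimethoxyphenyl)-2-(3,4,5-trimethoxyphenyl)-3,7-dioxabicyclo[3.3.0]octan-8-one, both aryl groups exo | O=C1O[C@@H](c2cc(OC)c(OC)c(OCc3ccccc3)c2)[C@@H]2CO[C@@H](c3cc(OC)c(OC)c(OC)c3)[C@H]12
A5 | alternative 2 | (R)-5-(3-benzyloxy-4,5-dimethoxyphenyl)furan-2(5H)-one | O=C1O[C@@H](c2cc(OC)c(OC)c(OCc3ccccc3)c2)C=C1
A6 | alternative 2 | [(chloromethoxy)(3,4,5-trimethoxyphenyl)methyl]trimethylsilane (racemic) | COc1cc(C(OCCl)[Si](C)(C)C)cc(OC)c1OC
A7 | alternative 3 | (2R,3S,4S)-4-(3-benzyloxy-4,5-dimethoxybenzyl)-3-(hydroxymethyl)-2-(3,4,5-trimethoxyphenyl)tetrahydrofuran | COc1cc(C[C@@H]2CO[C@@H](c3cc(OC)c(OC)c(OC)c3)[C@@H]2CO)cc(OCc2ccccc2)c1OC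
A8 | alternative 3 | (R)-2-[(S)-{[(E)-3-(3-benzyloxy-4,5-dimethoxyphenyl)prop-2-en-1-yl]oxy}(3,4,5-trimethoxyphenyl)methyl]oxirane | COc1cc([C@H](OC/C=C/c2cc(OC)c(OC)c(OCc3ccccc3)c2)[C@H]2CO2)cc(OC)c1OC
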